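**Retrosynthetic overview**

1. The target is epicatechin-(4β→6)-epicatechin-(4β→6)-epicatechin; the last step strips thirteen benzyl ethers and three C8 halogens from trimer 21.
2. Key disconnection in the middle unit: O1–C2 and C4–C6(bottom unit), giving cis-epoxy carbinol 19 and the 8-bromo bottom unit 3. Forward: Friedel–Crafts arylation at C4, then 6-endo epoxide opening by the C8a phenol closes ring C of the middle unit through O1–C2.
3. Enabling feature: C4 of the middle unit is benzylic to its phloroglucinol ring A (ortho OH, ortho/para ethers, so it ionises), the C8a oxygen is 1,5-related to C2, and C2 is benzylic to catechol ring B, so an epoxide across C2–C3 opens at C2.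
4. 19 comes from aryl iodide 12 (top-unit electrophile 6 plus symmetric diiodophenol 11, which fixes the 4β→6 connectivity before the ring exists) and cis-epoxy aldehyde 17 (Z-cinnamate 15, Jacobsen epoxidation).
5. Ring order: the pyran rings of the top and bottom units come intact from (−)-epicatechin; the middle pyran ring is formed last, in step 13.

Key step: step 13

Remark: 4β means the face trans to the C2 aryl group and the C3 oxygen of an epicatechin unit; the carbinol carbon of 19 is drawn undefined because both epimers should converge in step 13.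

**Route**

Step 1
Reactants: 1 (−)-epicatechin
Product: 2 5,7,3',4'-tetra-O-benzyl-(−)-epicatechin
Conditions: BnBr (4.2 equiv), K2CO3, DMF, argon, 0 °C → rt
Reagents that add atoms: benzyl bromide, BrCc1ccccc1
Why: Williamson etherification, in which the four phenols are alkylated under carbonate conditions that leave the secondary C3 alcohol untouched and affect no stereocentre.

Step 2
Reactants: 2 5,7,3',4'-tetra-O-benzyl-(−)-epicatechin
Product: 3 8-bromo-5,7,3',4'-tetra-O-benzyl-(−)-epicatechin
Conditions: NBS (1.0 equiv), CH2Cl2, −40 °C → rt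
Reagents that add atoms: N-bromosuccinimide, O=C1CCC(=O)N1Br
Why: Electrophilic aromatic bromination, expected at C8 of ring A (ortho to O1 and the C7 ether, para to the C5 ether) as the most nucleophilic position, which leaves C6 free for the later interflavan bond.

Step 3
Reactants: 2 5,7,3',4'-tetra-O-benzyl-(−)-epicatechin
Product: 4 4β-(2-ethoxyethoxy)-5,7,3',4'-tetra-O-benzylepicatechin
Conditions: DDQ (2 equiv), 2-ethoxyethanol (5 equiv), CH2Cl2, rt
Reagents that add atoms: 2-ethoxyethanol, CCOCCO
Why: DDQ-mediated benzylic oxidation, in which hydride abstraction at C4 gives a cation stabilised by the C5 and C7 ethers that the alcohol should trap trans to the C3 hydroxyl, setting C4 as 4β.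

Step 4
Reactants: 4 4β-(2-ethoxyethoxy)-5,7,3',4'-tetra-O-benzylepicatechin
Product: 5 8-bromo-4β-(2-ethoxyethoxy)-5,7,3',4'-tetra-O-benzylepicatechin
Conditions: NBS (1.0 equiv), CH2Cl2, −40 °C
Reagents that add atoms: N-bromosuccinimide, O=C1CCC(=O)N1Br
Why: Electrophilic aromatic bromination at C8 as in step 2, where the bromine deactivates ring A of the future top unit so that it cannot act as a nucleophile in steps 8 and 13.

Step 5
Reactants: 5 8-bromo-4β-(2-ethoxyethoxy)-5,7,3',4'-tetra-O-benzylepicatechin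
Product: 6 8-bromo-4β-(2-ethoxyethoxy)-3,5,7,3',4'-penta-O-benzylepicatechin
Conditions: NaH, BnBr, Bu4NI (cat.), THF/DMF, 0 °C → rt
Reagents that add atoms: benzyl bromide, BrCc1ccccc1
Why: Williamson etherification of the C3 alkoxide, so that this oxygen neither consumes organomagnesium reagent in step 12 nor traps the cation in step 13, and leaves with the other benzyl groups at the end.

Step 6
Reactants: 7 1,3-bis(benzyloxy)benzene
Product: 8 1,5-bis(benzyloxy)-2,4-diiodobenzene
Conditions: NIS (2.1 equiv), TFA (cat.), MeCN, 0 °C → rt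
Reagents that add atoms: N-iodosuccinimide, O=C1CCC(=O)N1I
Why: Electrophilic aromatic iodination, in which each iodine should enter para to one benzyloxy group and ortho to the other, the carbon between the two ethers being the most hindered.

Step 7
Reactants: 8 1,5-bis(benzyloxy)-2,4-diiodobenzene
Product: 11 3,5-bis(benzyloxy)-2,6-diiodophenol, via aryllithium 9 (not isolated), via diisopropyl arylboronate 10 (not isolated)
Conditions: B(OiPr)3 (1.5 equiv) present, LiN(iPr)2 (1.2 equiv), THF, −78 °C; then aq. NaOH, H2O2, 0 °C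
Reagents that add atoms: hydrogen peroxide, OO
Why: Deprotonation between two halogens followed by borylation and oxidation, where the C–H flanked by both iodines is the most acidic, the borate in the flask traps the aryllithium before halogen migration or aryne formation, and alkaline peroxide turns the C–B bond into the phenol.

Step 8
Reactants: 6 8-bromo-4β-(2-ethoxyethoxy)-3,5,7,3',4'-penta-O-benzylepicatechin; 11 3,5-bis(benzyloxy)-2,6-diiodophenol
Product: 12 4β-[2,6-bis(benzyloxy)-4-hydroxy-3,5-diiodophenyl]-8-bromo-3,5,7,3',4'-penta-O-benzylepicatechin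
Conditions: 11 (3 equiv), TMSOTf (0.1 equiv), CH2Cl2, −78 → −40 °C; Et3N quench
Reagents that add atoms: none
Why: Lewis-acid Friedel–Crafts coupling of the interflavan type, in which TMSOTf ionises the C4 ether of 6 and the only unsubstituted carbon of 11 (para to its hydroxyl) should attack the cation trans to the C3 benzyloxy group, setting top-unit C4 as 4β; 11 is symmetric, so either iodine can serve later.

Step 9
Reactants: 13 3,4-bis(benzyloxy)benzaldehyde; 14 ethyl 2-(diphenoxyphosphoryl)acetate
Product: 15 ethyl (Z)-3-[3,4-bis(benzyloxy)phenyl]prop-2-enoate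
Conditions: NaH, THF, −78 → 0 °C
Reagents that add atoms: none
Why: Ando-type Horner–Wadsworth–Emmons olefination, in which the diaryl phosphonate favours fast elimination from the syn oxaphosphetane and should give the Z-cinnamate.

Step 10
Reactants: 15 ethyl (Z)-3-[3,4-bis(benzyloxy)phenyl]prop-2-enoate
Product: 16 ethyl (2S,3S)-3-[3,4-bis(benzyloxy)phenyl]oxirane-2-carboxylate
Conditions: aq. NaOCl (pH 11), (S,S)-N,N'-bis(3,5-di-tert-butylsalicylidene)-1,2-cyclohexanediaminomanganese chloride (6 mol%), 4-phenylpyridine N-oxide (0.25 equiv), CH2Cl2, 4 °C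
Reagents that add atoms: sodium hypochlorite, [Na+].[O-]Cl
Why: Jacobsen epoxidation, for which Z-cinnamate esters are a preferred substrate class, with the (S,S) catalyst chosen as the enantiomer expected to deliver the cis-(2S,3S) glycidate that sets the future C2 and C3 of the middle unit.

Step 11
Reactants: 16 ethyl (2S,3S)-3-[3,4-bis(benzyloxy)phenyl]oxirane-2-carboxylate
Product: 17 (2S,3S)-3-[3,4-bis(benzyloxy)phenyl]oxirane-2-carbaldehyde
Conditions: i-Bu2AlH (1.05 equiv), CH2Cl2, −78 °C; MeOH, aq. potassium sodium tartrate; used crude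
Reagents that add atoms: none
Why: Partial ester reduction, in which the tetrahedral aluminium hemiacetal should persist at −78 °C and release the aldehyde on work-up with the cis-epoxide intact.

Step 12
Reactants: 12 4β-[2,6-bis(benzyloxy)-4-hydroxy-3,5-diiodophenyl]-8-bromo-3,5,7,3',4'-penta-O-benzylepicatechin; 17 (2S,3S)-3-[3,4-bis(benzyloxy)phenyl]oxirane-2-carbaldehyde
Product: 19 cis-epoxy carbinol of the top unit (one iodine of 12 replaced by the CH(OH)-oxiranyl chain), via arylmagnesium chloride 18 (not isolated)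
Conditions: MeMgCl (1.05 equiv), THF, −30 °C; i-PrMgCl·LiCl (1.1 equiv), −30 → −10 °C; 17 (1.3 equiv), −40 → −10 °C; aq. NH4Cl; filtration through Et3N-deactivated silica
Reagents that add atoms: none
Why: Iodine–magnesium exchange on a magnesium phenoxide followed by 1,2-addition to an aldehyde, where exchange should be selective for C–I over the C–Br bond of the top unit and stop after one iodine because the ring then carries two anionic sites; the new carbinol centre is uncontrolled and irrelevant.

Step 13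
Reactants: 19 cis-epoxy carbinol of the top unit; 3 8-bromo-5,7,3',4'-tetra-O-benzyl-(−)-epicatechin
Product: 21 protected trimer (8-bromo top unit, 8-iodo middle unit, 8-bromo bottom unit, both links 4β→6), via open-chain Friedel–Crafts adduct 20 (not isolated)
Conditions: 3 (3.0 equiv), BF3·OEt2 (0.3 equiv), 4 Å MS, CH2Cl2, −78 → −30 °C; Et3N quench
Reagents that add atoms: none
Why: Proposed new method: BF3 ionises the benzylic carbinol of 19 (ortho-hydroxy and ortho/para-benzyloxy donors on ring A of the middle unit) to an o-quinone-methide-type cation, which the free C6 of 3 captures in a Friedel–Crafts alkylation to give 20; the C8a phenol then opens the activated cis-epoxide at its benzylic carbon, closing the middle pyran ring through O1–C2 in a 6-endo-tet mode with inversion at C2 and release of epoxide strain. The closest known reaction types are the Lewis-acid interflavan coupling of C4-oxygenated flavans with 8-bromoflavan nucleophiles, the diastereoselective Friedel–Crafts arylation of benzylic cations bearing an α-stereocentre, and the acid-mediated 6-endo cyclisation of 2-(3-aryloxiranylmethyl)phenols to flavan-3-ols; their merger on a 2,3-epoxy-1-arylpropan-1-ol has no direct precedent. C4 is controlled by allylic 1,3-strain: the cation should hold H3 in the plane of ring A and the arene should enter anti to the epoxide C3–C2 bond, the face that the cis-disposed ring B also leaves open, which gives the 3,4-trans relationship; both carbinol epimers converge on the same cation, and a cation formed after prior ring closure would be attacked trans to O3 as well. C2 is fixed by stereospecific backside attack, so the cis-epoxide geometry becomes the 2,3-cis arrangement, and C3 keeps its oxygen and configuration. The step needs 6-endo over 5-exo opening, secured by the benzylic, catechol-stabilised C2 and the crowded C3; it needs C6 over C8 attack on 3, secured by the bromine; and it needs the electrophile not to oligomerise, secured by its fully substituted ring A and the bromine-deactivated ring A of the top unit.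

Step 14
Reactants: 21 protected trimer
Product: 22 epicatechin-(4β→6)-epicatechin-(4β→6)-epicatechin
Conditions: H2 (1–4 bar), Pd(OH)2/C, Et3N (4 equiv), THF/MeOH/H2O, rt; filtration under argon, lyophilisation
Reagents that add atoms: none
Why: Catalytic hydrogenolysis, which should remove all thirteen benzyl ethers and the three C8 halogens in one operation, with triethylamine taking up the hydrogen halides and no stereocentre touched.

**Compound list**

1 | (−)-epicatechin, (2R,3R)-2-(3,4-dihydroxyphenyl)chromane-3,5,7-triol | Oc1cc(O)c2c(c1)O[C@H](c1ccc(O)c(O)c1)[C@H](O)C2 | starting material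
2 | 5,7,3',4'-tetra-O-benzyl-(−)-epicatechin (3-OH free) | c1ccccc1COc1cc(OCc2ccccc2)c2c(c1)O[C@H](c1ccc(OCc3ccccc3)c(OCc3ccccc3)c1)[C@H](O)C2 | intermediate
3 | 8-bromo-5,7,3',4'-tetra-O-benzyl-(−)-epicatechin (bottom unit) | c1ccccc1COc1cc(OCc2ccccc2)c2c(c1Br)O[C@H](c1ccc(OCc3ccccc3)c(OCc3ccccc3)c1)[C@H](O)C2 | intermediate
4 | 4β-(2-ethoxyethoxy)-5,7,3',4'-tetra-O-benzylepicatechin (2,3-cis, 3,4-trans) | c1ccccc1COc1cc(OCc2ccccc2)c2c(c1)O[C@H](c1ccc(OCc3ccccc3)c(OCc3ccccc3)c1)[C@H](O)[C@H]2OCCOCC | intermediate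
5 | 8-bromo-4β-(2-ethoxyethoxy)-5,7,3',4'-tetra-O-benzylepicatechin | c1ccccc1COc1cc(OCc2ccccc2)c2c(c1Br)O[C@H](c1ccc(OCc3ccccc3)c(OCc3ccccc3)c1)[C@H](O)[C@H]2OCCOCC | intermediate
6 | 8-bromo-4β-(2-ethoxyethoxy)-3,5,7,3',4'-penta-O-benzylepicatechin (top-unit electrophile) | c1ccccc1COc1cc(OCc2ccccc2)c2c(c1Br)O[C@H](c1ccc(OCc3ccccc3)c(OCc3ccccc3)c1)[C@H](OCc1ccccc1)[C@H]2OCCOCC | intermediate
7 | 1,3-bis(benzyloxy)benzene | c1ccccc1COc1cccc(OCc2ccccc2)c1 | starting material
8 | 1,5-bis(benzyloxy)-2,4-diiodobenzene | c1ccccc1COc1cc(OCc2ccccc2)c(I)cc1I | intermediate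
9 | [3,5-bis(benzyloxy)-2,6-diiodophenyl]lithium | c1ccccc1COc1cc(OCc2ccccc2)c(I)c([Li])c1I | intermediate
10 | diisopropyl [3,5-bis(benzyloxy)-2,6-diiodophenyl]boronate | c1ccccc1COc1cc(OCc2ccccc2)c(I)c(B(OC(C)C)OC(C)C)c1I | intermediate
11 | 3,5-bis(benzyloxy)-2,6-diiodophenol | c1ccccc1COc1cc(OCc2ccccc2)c(I)c(O)c1I | intermediate
12 | 4β-[2,6-bis(benzyloxy)-4-hydroxy-3,5-diiodophenyl]-8-bromo-3,5,7,3',4'-penta-O-benzylepicatechin | c1ccccc1COc1cc(OCc2ccccc2)c2c(c1Br)O[C@H](c1ccc(OCc3ccccc3)c(OCc3ccccc3)c1)[C@H](OCc1ccccc1)[C@H]2c1c(OCc2ccccc2)c(I)c(O)c(I)c1OCc1ccccc1 | intermediate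
13 | 3,4-bis(benzyloxy)benzaldehyde | O=Cc1ccc(OCc2ccccc2)c(OCc2ccccc2)c1 | starting material
14 | ethyl 2-(diphenoxyphosphoryl)acetate | CCOC(=O)CP(=O)(Oc1ccccc1)Oc1ccccc1 | starting material
15 | ethyl (Z)-3-[3,4-bis(benzyloxy)phenyl]prop-2-enoate | CCOC(=O)/C=C\c1ccc(OCc2ccccc2)c(OCc2ccccc2)c1 | intermediate
16 | ethyl (2S,3S)-3-[3,4-bis(benzyloxy)phenyl]oxirane-2-carboxylate (cis) | CCOC(=O)[C@H]1O[C@H]1c1ccc(OCc2ccccc2)c(OCc2ccccc2)c1 | intermediate
17 | (2S,3S)-3-[3,4-bis(benzyloxy)phenyl]oxirane-2-carbaldehyde (cis) | O=C[C@H]1O[C@H]1c1ccc(OCc2ccccc2)c(OCc2ccccc2)c1 | intermediate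
18 | chloromagnesium phenoxide / arylmagnesium chloride derived from 12 (one iodine exchanged) | c1ccccc1COc1cc(OCc2ccccc2)c2c(c1Br)O[C@H](c1ccc(OCc3ccccc3)c(OCc3ccccc3)c1)[C@H](OCc1ccccc1)[C@H]2c1c(OCc2ccccc2)c(I)c(O[Mg]Cl)c([Mg]Cl)c1OCc1ccccc1 | intermediate
19 | cis-epoxy carbinol: 12 with one iodine replaced by CH(OH)-[(2R,3S)-3-(3,4-bis(benzyloxy)phenyl)oxiran-2-yl], both carbinol epimers | c1ccccc1COc1cc(OCc2ccccc2)c2c(c1Br)O[C@H](c1ccc(OCc3ccccc3)c(OCc3ccccc3)c1)[C@H](OCc1ccccc1)[C@H]2c1c(OCc2ccccc2)c(I)c(O)c(C(O)[C@H]2O[C@H]2c2ccc(OCc3ccccc3)c(OCc3ccccc3)c2)c1OCc1ccccc1 | intermediate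
20 | open-chain Friedel–Crafts adduct: 19 with the carbinol OH replaced by C6 of 3, cis-epoxide and free phenol intact, C4 configured as in 21 | c1ccccc1COc1cc(OCc2ccccc2)c2c(c1Br)O[C@H](c1ccc(OCc3ccccc3)c(OCc3ccccc3)c1)[C@H](OCc1ccccc1)[C@H]2c1c(OCc2ccccc2)c(I)c(O)c([C@H](c4c(OCc5ccccc5)c(Br)c6c(c4OCc5ccccc5)C[C@@H](O)[C@@H](c4ccc(OCc5ccccc5)c(OCc5ccccc5)c4)O6)[C@H]2O[C@H]2c2ccc(OCc3ccccc3)c(OCc3ccccc3)c2)c1OCc1ccccc1 | intermediate
21 | protected trimer: [8-bromo-3,5,7,3',4'-penta-O-benzylepicatechin]-(4β→6)-[8-iodo-5,7,3',4'-tetra-O-benzylepicatechin]-(4β→6)-[8-bromo-5,7,3',4'-tetra-O-benzylepicatechin] | c1ccccc1COc1cc(OCc2ccccc2)c2c(c1Br)O[C@H](c1ccc(OCc3ccccc3)c(OCc3ccccc3)c1)[C@H](OCc1ccccc1)[C@H]2c1c(OCc4ccccc4)c(I)c2c(c1OCc4ccccc4)[C@H](c1c(OCc4ccccc4)c(Br)c3c(c1OCc4ccccc4)C[C@@H](O)[C@@H](c1ccc(OCc4ccccc4)c(OCc4ccccc4)c1)O3)[C@@H](O)[C@@H](c1ccc(OCc4ccccc4)c(OCc4ccccc4)c1)O2 | intermediate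
22 | epicatechin-(4β→6)-epicatechin-(4β→6)-epicatechin | Oc1cc(O)c2c(c1)O[C@H](c1ccc(O)c(O)c1)[C@H](O)[C@H]2c1c(O)cc2c(c1O)[C@H](c1c(O)cc3c(c1O)C[C@@H](O)[C@@H](c1ccc(O)c(O)c1)O3)[C@@H](O)[C@@H](c1ccc(O)c(O)c1)O2 | target

**Step count and risks**

Total step count: 14. Longest linear sequence: 8 steps (1, 3, 4, 5, 8, 12, 13, 14).

Steps most likely to fail:

1. Step 13 (Proposed new method). What may go wrong: loss of stereochemical fidelity at C2 through unimolecular opening of the catechol-activated epoxide, rearrangement of the epoxide to a ketone before the phenol closes the ring, or poor facial selectivity when the open-chain cation is arylated at C4. Fallback with known chemistry, from 19 back to 21: 19 is treated with pyridinium p-toluenesulfonate (cat.) and 2-ethoxyethanol (10 equiv) in CH2Cl2 at 0 °C. The phenol should open the epoxide in the 6-endo sense while the benzylic carbinol exchanges to its ether, giving the closed middle ring as the 4-(2-ethoxyethoxy)flavan-3-ol F1 (C4 epimers). F1 is then coupled with 3 (3 equiv) under TMSOTf (cat.), CH2Cl2, −78 °C, the standard coupling through a cyclic C4 cation with trans attack, to return to 21.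

2. Step 12. What may go wrong: sluggish or unselective halogen–metal exchange on the crowded phenoxide, opening of the epoxide by magnesium halide, and ionisation of the electron-rich carbinol during isolation. Fallback, from 16 and 12 back to 19: 16 is converted with MeNH(OMe)·HCl and i-PrMgCl (THF, −20 °C) into (2S,3S)-3-[3,4-bis(benzyloxy)phenyl]-N-methoxy-N-methyloxirane-2-carboxamide F2. F2 acylates 18 (made from 12 as in step 12) to give the hydrogen-bonded cis-epoxy ketone F3, which can be purified and stored. Luche reduction (NaBH4, CeCl3·7H2O, MeOH/THF, −40 °C) immediately before use returns to 19.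

3. Step 10. What may go wrong: erosion of the cis geometry by stepwise oxygen transfer to an electron-rich styrene-type alkene, and insufficient enantioselectivity. Fallback, from 15 back to 17: 15 is reduced with i-Bu2AlH (2.2 equiv, CH2Cl2, −78 °C) to (Z)-3-[3,4-bis(benzyloxy)phenyl]prop-2-en-1-ol F4. Sharpless asymmetric epoxidation (Ti(OiPr)4, D-(−)-diisopropyl tartrate, t-BuOOH, 4 Å MS, CH2Cl2, −20 °C) should give [(2R,3S)-3-[3,4-bis(benzyloxy)phenyl]oxiran-2-yl]methanol F5. Dess–Martin oxidation (NaHCO3, CH2Cl2, 0 °C) returns to 17.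

Further compounds
F1 | step 13 | closed middle unit as C4 ether: [8-bromo-3,5,7,3',4'-penta-O-benzylepicatechin]-(4β→6)-[4-(2-ethoxyethoxy)-8-iodo-5,7,3',4'-tetra-O-benzylepicatechin], C4 epimers | c1ccccc1COc1cc(OCc2ccccc2)c2c(c1Br)O[C@H](c1ccc(OCc3ccccc3)c(OCc3ccccc3)c1)[C@H](OCc1ccccc1)[C@H]2c1c(OCc4ccccc4)c(I)c2c(c1OCc4ccccc4)C(OCCOCC)[C@@H](O)[C@@H](c1ccc(OCc4ccccc4)c(OCc4ccccc4)c1)O2
F2 | step 12 | (2S,3S)-3-[3,4-bis(benzyloxy)phenyl]-N-methoxy-N-methyloxirane-2-carboxamide | CON(C)C(=O)[C@H]1O[C@H]1c1ccc(OCc2ccccc2)c(OCc2ccccc2)c1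
F3 | step 12 | cis-epoxy ketone: 19 with the carbinol oxidised to C=O, oxirane (2S,3S) | c1ccccc1COc1cc(OCc2ccccc2)c2c(c1Br)O[C@H](c1ccc(OCc3ccccc3)c(OCc3ccccc3)c1)[C@H](OCc1ccccc1)[C@H]2c1c(OCc2ccccc2)c(I)c(O)c(C(=O)[C@H]2O[C@H]2c2ccc(OCc3ccccc3)c(OCc3ccccc3)c2)c1OCc1ccccc1
F4 | step 10 | (Z)-3-[3,4-bis(benzyloxy)phenyl]prop-2-en-1-ol | OC/C=C\c1ccc(OCc2ccccc2)c(OCc2ccccc2)c1
F5 | step 10 | [(2R,3S)-3-[3,4-bis(benzyloxy)phenyl]oxiran-2-yl]methanol | OC[C@H]1O[C@H]1c1ccc(OCc2ccccc2)c(OCc2ccccc2)c1
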